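Ring C is cut at O1–C2 (cyclodehydration) and at C2–C3 (acylation of an ω-oxygenated ketone enolate by the ring B chromene acid chloride). The side chain is then cut at C3–C4 (alkoxymethyllithium addition) and at C4–C4a (ortho-formylation).
Ring A is cut at C8–C8a, C6–C7 and C4a–C8a into 3-ethoxycyclobutenone and the TIPS ynol ether that carries the 1,1-dimethylallyl group. The ynol ether goes back to a 2,2-dimethylbut-3-enoate.
Enabling feature: in ring A the tertiary carbon sits on C8, between the oxygens on C7 and C8a and para to the oxygen on C5, while C6 and C4a carry hydrogen. The alkyne substituent of a vinylketene/siloxyalkyne benzannulation ends up in exactly this position.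
Forward order: ring A forms first, then C4 and C3 are added at C4a. In parallel the pyran ring is fused to ring B by a propargyl Claisen cascade. The halves join at C2–C3, ring C closes last, and the MOM, ethyl and TIPS groups are then removed.
Stereochemistry: the target has no stereocentre and its pyran alkene is cis by ring constraint. The transient centres of the route are racemic and are erased.

Key step: step 2

Assumption: 3-ethoxycyclobut-2-en-1-one, methyl 2,2-dimethylbut-3-enoate and tributyl[(methoxymethoxy)methyl]stannane are taken as catalogue chemicals.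

Step 1
Reactants: 1 methyl 2,2-dimethylbut-3-enoate
Product: 4 (3,3-dimethylpent-4-en-1-yn-1-yloxy)triisopropylsilane, via lithium dibromoenolate 2 (not isolated), via lithium ynolate 3 (not isolated)
Conditions: CH2Br2, LiTMP, THF, −78 °C; n-BuLi, −78 → 20 °C; TIPSCl, −78 → 0 °C
Reagents that add atoms: dibromomethane BrCBr; chlorotriisopropylsilane CC(C)[Si](Cl)(C(C)C)C(C)C
Why: Kowalski ynolate synthesis, in which acylation of LiCHBr2 gives the dibromo enolate, bromine–lithium exchange triggers the carbenoid 1,2-shift of the tertiary alkyl group, and bulky TIPSCl silylates the ynolate at oxygen because its carbon terminus is neopentyl-like.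

Step 2
Reactants: 4 (3,3-dimethylpent-4-en-1-yn-1-yloxy)triisopropylsilane; 5 3-ethoxycyclobut-2-en-1-one
Product: 10 5-ethoxy-2-(2-methylbut-3-en-2-yl)-3-(triisopropylsilyloxy)phenol, via vinylketene 6 (not isolated), via vinylcyclobutenone 7 (not isolated), via dienylketene 8 (not isolated), via cyclohexadienone 9 (not isolated)
Conditions: 4 (1.2 equiv), toluene (1 M), sealed tube, 80 °C, then 110 °C
Reagents that add atoms: none
Why: Heating opens 5 by 4π electrocyclic cleavage to the (2-ethoxyvinyl)ketene 6, which adds 4 in a [2+2] cycloaddition to 7; a second 4π opening gives 8, 6π electrocyclisation gives 9, and enolisation gives 10. This is the Danheiser benzannulation of a cyclobutenone with a siloxyalkyne, the established route to resorcinol monosilyl ethers that carry the alkyne substituent between the two oxygens. Ring A, the only ring formed, closes by the thermal disrotatory 6π electrocyclisation of 8, which joins the ketene carbon (C8a) to the terminal methylene (C4a) after C8–C8a and C6–C7 were made in the [2+2] event. No stereocentre is created in 10, since C4 of 7 is racemic and returns to sp2 when that ring opens. The step needs a single regiochemistry in the [2+2] addition, and the oxygen lone pair of the ynol ether secures it by making the carbon that bears the tertiary group the nucleophilic terminus, which bonds to the electrophilic ketene carbonyl carbon and so places the group between C–OH and C–OTIPS and para to OEt. The unactivated vinyl group cannot compete with the ynol ether as ketenophile, the reversible opening of 5 keeps the ketene concentration low while the hindered alkyne reacts, and the slight excess of 4 limits acylation of 10 by 6.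

Step 3
Reactants: 10 5-ethoxy-2-(2-methylbut-3-en-2-yl)-3-(triisopropylsilyloxy)phenol
Product: 11 6-ethoxy-2-hydroxy-3-(2-methylbut-3-en-2-yl)-4-(triisopropylsilyloxy)benzaldehyde
Conditions: MgCl2, Et3N, (CH2O)n, MeCN, reflux; cold 1 M HCl
Reagents that add atoms: paraformaldehyde (as formaldehyde) C=O
Why: Casnati–Skattebøl ortho-formylation, in which the magnesium phenoxide delivers formaldehyde only ortho to its oxygen, so with C8 blocked only C4a can react (as with 2-tert-butylphenols), and a second formaldehyde oxidises the benzylic alkoxide by hydride transfer.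

Step 4
Reactants: 11 6-ethoxy-2-hydroxy-3-(2-methylbut-3-en-2-yl)-4-(triisopropylsilyloxy)benzaldehyde
Product: 12 1-[6-ethoxy-2-hydroxy-3-(2-methylbut-3-en-2-yl)-4-(triisopropylsilyloxy)phenyl]-2-(methoxymethoxy)ethan-1-ol (racemic)
Conditions: NaH, THF, 0 °C; LiCH2OMOM (from Bu3SnCH2OMOM, n-BuLi, THF, −78 °C), −78 °C; aq NH4Cl
Reagents that add atoms: tributyl[(methoxymethoxy)methyl]stannane CCCC[Sn](CCCC)(CCCC)COCOC
Why: Tin–lithium exchange gives the α-alkoxymethyllithium, which adds 1,2 to the aldehyde of the preformed sodium phenoxide; the new carbinol centre forms without control, is racemic, and is erased in step 5.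

Step 5
Reactants: 12 1-[6-ethoxy-2-hydroxy-3-(2-methylbut-3-en-2-yl)-4-(triisopropylsilyloxy)phenyl]-2-(methoxymethoxy)ethan-1-ol
Product: 13 1-[6-ethoxy-2-hydroxy-3-(2-methylbut-3-en-2-yl)-4-(triisopropylsilyloxy)phenyl]-2-(methoxymethoxy)ethan-1-one
Conditions: activated MnO2, CH2Cl2, rt
Reagents that add atoms: none
Why: Benzylic alcohol oxidation with MnO2, which is fast for an electron-rich ortho-hydroxybenzylic alcohol, leaves the isolated vinyl group and the MOM and TIPS ethers alone, and ends at a ketone stabilised by its chelated phenol hydrogen bond.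

Step 6
Reactants: 14 3,4-dihydroxybenzaldehyde; 15 3-chloro-3-methylbut-1-yne
Product: 16 3-hydroxy-4-(2-methylbut-3-yn-2-yloxy)benzaldehyde
Conditions: K2CO3 (1.1 equiv), KI (cat.), CuI (cat.), DMF, 60 °C
Reagents that add atoms: none
Why: Copper-assisted Williamson-type propargylation, in which one equivalent of weak base ionises only the more acidic 4-hydroxyl (para to the formyl group), so the tertiary propargyl chloride is taken up at O4.

Step 7
Reactants: 16 3-hydroxy-4-(2-methylbut-3-yn-2-yloxy)benzaldehyde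
Product: 17 3-(methoxymethoxy)-4-(2-methylbut-3-yn-2-yloxy)benzaldehyde
Conditions: MOMCl, i-Pr2NEt, CH2Cl2, 0 °C → rt
Reagents that add atoms: chloromethyl methyl ether COCCl
Why: Standard MOM ether formation on the remaining phenol, which keeps that hydroxyl from adding to the alkyne on heating and masks it for the later strong-base step.

Step 8
Reactants: 17 3-(methoxymethoxy)-4-(2-methylbut-3-yn-2-yloxy)benzaldehyde
Product: 18 8-(methoxymethoxy)-2,2-dimethyl-2H-chromene-6-carbaldehyde
Conditions: N,N-diethylaniline, 190 °C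
Reagents that add atoms: none
Why: Aromatic propargyl Claisen rearrangement to C5, the only free ortho position, followed by 1,5-hydrogen shift and oxa-6π electrocyclisation, which is the standard thermal route to 2,2-dimethylchromenes.

Step 9
Reactants: 18 8-(methoxymethoxy)-2,2-dimethyl-2H-chromene-6-carbaldehyde
Product: 19 8-(methoxymethoxy)-2,2-dimethyl-2H-chromene-6-carboxylic acid
Conditions: NaClO2, NaH2PO4, 2-methylbut-2-ene, t-BuOH–H2O, rt
Reagents that add atoms: sodium chlorite [Na+].[O-]Cl=O
Why: Pinnick oxidation, selective for the aldehyde, with the excess trisubstituted alkene scavenging the hypochlorous acid before it can reach the chromene double bond.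

Step 10
Reactants: 13 1-[6-ethoxy-2-hydroxy-3-(2-methylbut-3-en-2-yl)-4-(triisopropylsilyloxy)phenyl]-2-(methoxymethoxy)ethan-1-one; 19 8-(methoxymethoxy)-2,2-dimethyl-2H-chromene-6-carboxylic acid
Product: 21 1-[6-ethoxy-2-hydroxy-3-(2-methylbut-3-en-2-yl)-4-(triisopropylsilyloxy)phenyl]-2-(methoxymethoxy)-3-[8-(methoxymethoxy)-2,2-dimethyl-2H-chromen-6-yl]propane-1,3-dione (racemic; enolisable), via acid chloride 20 (not isolated)
Conditions: 19, 1-chloro-N,N,2-trimethylprop-1-en-1-amine, CH2Cl2, 0 °C → rt, solvent changed to THF; 13, LiHMDS (3.3 equiv), THF, −78 → −20 °C; then 20, −78 °C → rt; aq NH4Cl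
Reagents that add atoms: none
Why: Enolate-acylation variant of the Baker–Venkataraman synthesis, in which the dilithio phenoxide–enolate of 13 is acylated at carbon by 20 (any aroyl ester formed at the hindered phenoxide is carried to the same diketone by base-induced acyl transfer), the neutral chloroenamine spares the MOM ether, and the new centre at C3 is racemic, enolisable and lost in step 11.

Step 11
Reactants: 21 1-[6-ethoxy-2-hydroxy-3-(2-methylbut-3-en-2-yl)-4-(triisopropylsilyloxy)phenyl]-2-(methoxymethoxy)-3-[8-(methoxymethoxy)-2,2-dimethyl-2H-chromen-6-yl]propane-1,3-dione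
Product: 22 5-ethoxy-3-hydroxy-2-(8-hydroxy-2,2-dimethyl-2H-chromen-6-yl)-8-(2-methylbut-3-en-2-yl)-7-(triisopropylsilyloxy)-4H-chromen-4-one
Conditions: p-TsOH·H2O (cat.), MeOH–THF, 50 °C
Reagents that add atoms: none
Why: Acid-catalysed cyclodehydration of an ortho-hydroxyaryl β-diketone closes ring C through the C2 hemiketal and loss of water, while the same acid transacetalises both MOM groups to methanol; the monosubstituted vinyl group, the chromene and the shielded aryl TIPS ether tolerate these mild conditions.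

Step 12
Reactants: 22 5-ethoxy-3-hydroxy-2-(8-hydroxy-2,2-dimethyl-2H-chromen-6-yl)-8-(2-methylbut-3-en-2-yl)-7-(triisopropylsilyloxy)-4H-chromen-4-one
Product: 23 3,5-dihydroxy-2-(8-hydroxy-2,2-dimethyl-2H-chromen-6-yl)-8-(2-methylbut-3-en-2-yl)-7-(triisopropylsilyloxy)-4H-chromen-4-one
Conditions: BCl3 (4 equiv), CH2Cl2, −78 → −10 °C; ice–water
Reagents that add atoms: none
Why: Chelation-assisted ether cleavage, in which boron bridges the C4 carbonyl and the peri oxygen at C5 in a six-membered chelate so that chloride attacks only this ethyl group, while the silyl group kept on O7 leaves no free phenol beside the vinyl group during the acid exposure.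

Step 13
Reactants: 23 3,5-dihydroxy-2-(8-hydroxy-2,2-dimethyl-2H-chromen-6-yl)-8-(2-methylbut-3-en-2-yl)-7-(triisopropylsilyloxy)-4H-chromen-4-one
Product: 24 broussonol A
Conditions: TBAF, AcOH (1:1), THF, 0 °C, argon
Reagents that add atoms: none
Why: Fluoride-induced desilylation of an aryl silyl ether whose phenoxide, conjugated with the C4 carbonyl, is a good leaving group, with acetic acid buffering to protect the oxidisable flavonol from base.

Compound list
1 | methyl 2,2-dimethylbut-3-enoate | COC(=O)C(C)(C)C=C | starting material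
2 | lithium 1,1-dibromo-3,3-dimethylpenta-1,4-dien-2-olate | [Li]OC(=C(Br)Br)C(C)(C)C=C | intermediate
3 | lithium 3,3-dimethylpent-4-en-1-yn-1-olate | [Li]OC#CC(C)(C)C=C | intermediate
4 | (3,3-dimethylpent-4-en-1-yn-1-yloxy)triisopropylsilane | C=CC(C)(C)C#CO[Si](C(C)C)(C(C)C)C(C)C | intermediate
5 | 3-ethoxycyclobut-2-en-1-one | CCOC1=CC(=O)C1 | starting material
6 | 3-ethoxybuta-1,3-dien-1-one | CCOC(=C)C=C=O | intermediate
7 | 4-(1-ethoxyvinyl)-2-(2-methylbut-3-en-2-yl)-3-(triisopropylsilyloxy)cyclobut-2-en-1-one (racemic) | CCOC(=C)C1C(=O)C(C(C)(C)C=C)=C1O[Si](C(C)C)(C(C)C)C(C)C | intermediate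
8 | (3E)-5-ethoxy-2-(2-methylbut-3-en-2-yl)-3-(triisopropylsilyloxy)hexa-1,3,5-trien-1-one | O=C=C(C(C)(C)C=C)/C(O[Si](C(C)C)(C(C)C)C(C)C)=C\C(=C)OCC | intermediate
9 | 5-ethoxy-2-(2-methylbut-3-en-2-yl)-3-(triisopropylsilyloxy)cyclohexa-2,4-dien-1-one | O=C1CC(OCC)=CC(O[Si](C(C)C)(C(C)C)C(C)C)=C1C(C)(C)C=C | intermediate
10 | 5-ethoxy-2-(2-methylbut-3-en-2-yl)-3-(triisopropylsilyloxy)phenol | C=CC(C)(C)c1c(O)cc(OCC)cc1O[Si](C(C)C)(C(C)C)C(C)C | intermediate
11 | 6-ethoxy-2-hydroxy-3-(2-methylbut-3-en-2-yl)-4-(triisopropylsilyloxy)benzaldehyde | C=CC(C)(C)c1c(O)c(C=O)c(OCC)cc1O[Si](C(C)C)(C(C)C)C(C)C | intermediate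
12 | 1-[6-ethoxy-2-hydroxy-3-(2-methylbut-3-en-2-yl)-4-(triisopropylsilyloxy)phenyl]-2-(methoxymethoxy)ethan-1-ol (racemic) | C=CC(C)(C)c1c(O)c(C(O)COCOC)c(OCC)cc1O[Si](C(C)C)(C(C)C)C(C)C | intermediate
13 | 1-[6-ethoxy-2-hydroxy-3-(2-methylbut-3-en-2-yl)-4-(triisopropylsilyloxy)phenyl]-2-(methoxymethoxy)ethan-1-one | C=CC(C)(C)c1c(O)c(C(=O)COCOC)c(OCC)cc1O[Si](C(C)C)(C(C)C)C(C)C | intermediate
14 | 3,4-dihydroxybenzaldehyde | O=Cc1ccc(O)c(O)c1 | starting material
15 | 3-chloro-3-methylbut-1-yne | C#CC(C)(C)Cl | starting material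
16 | 3-hydroxy-4-(2-methylbut-3-yn-2-yloxy)benzaldehyde | C#CC(C)(C)Oc1ccc(C=O)cc1O | intermediate
17 | 3-(methoxymethoxy)-4-(2-methylbut-3-yn-2-yloxy)benzaldehyde | C#CC(C)(C)Oc1ccc(C=O)cc1OCOC | intermediate
18 | 8-(methoxymethoxy)-2,2-dimethyl-2H-chromene-6-carbaldehyde | COCOc1cc(C=O)cc2C=CC(C)(C)Oc12 | intermediate
19 | 8-(methoxymethoxy)-2,2-dimethyl-2H-chromene-6-carboxylic acid | COCOc1cc(C(=O)O)cc2C=CC(C)(C)Oc12 | intermediate
20 | 8-(methoxymethoxy)-2,2-dimethyl-2H-chromene-6-carbonyl chloride | COCOc1cc(C(=O)Cl)cc2C=CC(C)(C)Oc12 | intermediate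
21 | 1-[6-ethoxy-2-hydroxy-3-(2-methylbut-3-en-2-yl)-4-(triisopropylsilyloxy)phenyl]-2-(methoxymethoxy)-3-[8-(methoxymethoxy)-2,2-dimethyl-2H-chromen-6-yl]propane-1,3-dione (racemic; enolisable) | C=CC(C)(C)c1c(O)c(C(=O)C(OCOC)C(=O)c2cc(OCOC)c3OC(C)(C)C=Cc3c2)c(OCC)cc1O[Si](C(C)C)(C(C)C)C(C)C | intermediate
22 | 5-ethoxy-3-hydroxy-2-(8-hydroxy-2,2-dimethyl-2H-chromen-6-yl)-8-(2-methylbut-3-en-2-yl)-7-(triisopropylsilyloxy)-4H-chromen-4-one | C=CC(C)(C)c1c(O[Si](C(C)C)(C(C)C)C(C)C)cc(OCC)c2c(=O)c(O)c(-c3cc(O)c4c(c3)C=CC(C)(C)O4)oc12 | intermediate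
23 | 3,5-dihydroxy-2-(8-hydroxy-2,2-dimethyl-2H-chromen-6-yl)-8-(2-methylbut-3-en-2-yl)-7-(triisopropylsilyloxy)-4H-chromen-4-one | C=CC(C)(C)c1c(O[Si](C(C)C)(C(C)C)C(C)C)cc(O)c2c(=O)c(O)c(-c3cc(O)c4c(c3)C=CC(C)(C)O4)oc12 | intermediate
24 | broussonol A, 3,5,7-trihydroxy-2-(8-hydroxy-2,2-dimethyl-2H-chromen-6-yl)-8-(2-methylbut-3-en-2-yl)-4H-chromen-4-one | C=CC(C)(C)c1c(O)cc(O)c2c(=O)c(O)c(-c3cc(O)c4c(c3)C=CC(C)(C)O4)oc12 | target

Total step count: 13.
Longest linear sequence: 9 steps (steps 1–5 and 10–13, from 1). The ring B branch from 14 runs 8 steps (steps 6–9 and 10–13).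

Steps most likely to fail

Step 2. The first C–C bond must form at an alkyne carbon that carries a quaternary centre. If this cycloaddition is slower than self-condensation of the vinylketene, or slower than capture of the ketene by phenol already formed, the cascade starves before ring A can close.

The fallback sets out from lithium ynolate 3 (made as in step 1 and left unsilylated) and comes back at phenol 10.
- Ethoxyacetylene is lithiated (n-BuLi) and silylated (TIPSOTf) to (ethoxyethynyl)triisopropylsilane F1.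
- [2+2] Cycloaddition with dichloroketene (Cl3CCOCl, activated Zn, Et2O) should give 4,4-dichloro-3-ethoxy-2-(triisopropylsilyl)cyclobut-2-en-1-one F2.
- Reductive dechlorination (Zn, AcOH, TMEDA, EtOH) should give 3-ethoxy-2-(triisopropylsilyl)cyclobut-2-en-1-one F3.
- Heating should open F3 to the silyl-stabilised, isolable vinylketene 3-ethoxy-2-(triisopropylsilyl)buta-1,3-dien-1-one F4.
- Ynolate 3 is anionic, far more nucleophilic than 4 and free of the silyl group. It is C-acylated by F4 (THF, −78 °C → rt). 6π electrocyclic closure, tautomerisation and a 1,3 shift of silicon from carbon to oxygen should then deliver 10 on protonation (ynolate/silylvinylketene benzannulation).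

Step 1. Addition of LiCHBr2 to the α-quaternary ester may be slow. The carbenoid may be protonated or may decompose before the tertiary group migrates, and part of the silylation may occur at carbon.

The fallback sets out from ester 1 and comes back at ynolate 3, and so at 4.
- Reduction with i-Bu2AlH (CH2Cl2, −78 °C) gives 2,2-dimethylbut-3-enal F5.
- Corey–Fuchs olefination (CBr4, PPh3) gives 1,1-dibromo-3,3-dimethylpenta-1,4-diene F6.
- n-BuLi (2 equiv, THF, −78 °C) gives (3,3-dimethylpent-4-en-1-yn-1-yl)lithium F7.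
- F7 is oxidised in the same flask by t-BuOOLi (from t-BuOOH and LiHMDS) to 3, which is trapped with TIPSOTf as 4. No volatile alkyne has to be isolated.

Step 12. An ethyl ether cleaves more slowly than a methyl ether, so the Lewis acid exposure is prolonged. HCl liberated from the free hydroxyls may add to the chromene double bond. Premature loss of the TIPS group would allow the 7-hydroxyl to cyclise onto the vinyl group.

The fallback sets out from aldehyde 11 and comes back at 23. It exchanges the ethyl group while the molecule is still small.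
- MgI2 etherate (toluene–Et2O, 60 °C) cleaves the ether chelated to the formyl group. This gives 2,6-dihydroxy-3-(2-methylbut-3-en-2-yl)-4-(triisopropylsilyloxy)benzaldehyde F8.
- MOMCl (1 equiv) with i-Pr2NEt takes the unhindered 6-hydroxyl, because the 2-hydroxyl lies beside the quaternary carbon. This gives 2-hydroxy-6-(methoxymethoxy)-3-(2-methylbut-3-en-2-yl)-4-(triisopropylsilyloxy)benzaldehyde F9.
- The operations of step 4 give 1-[2-hydroxy-6-(methoxymethoxy)-3-(2-methylbut-3-en-2-yl)-4-(triisopropylsilyloxy)phenyl]-2-(methoxymethoxy)ethan-1-ol F10.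
- The operations of step 5 give 1-[2-hydroxy-6-(methoxymethoxy)-3-(2-methylbut-3-en-2-yl)-4-(triisopropylsilyloxy)phenyl]-2-(methoxymethoxy)ethan-1-one F11.
- The operations of step 10 (with 20) give 1-[2-hydroxy-6-(methoxymethoxy)-3-(2-methylbut-3-en-2-yl)-4-(triisopropylsilyloxy)phenyl]-2-(methoxymethoxy)-3-[8-(methoxymethoxy)-2,2-dimethyl-2H-chromen-6-yl]propane-1,3-dione F12.
- The acid treatment of step 11 then removes three MOM groups while ring C closes and should give 23 directly, so BCl3 never meets the chromene.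

Further compounds
F1 | step 2 | (ethoxyethynyl)triisopropylsilane | CCOC#C[Si](C(C)C)(C(C)C)C(C)C
F2 | step 2 | 4,4-dichloro-3-ethoxy-2-(triisopropylsilyl)cyclobut-2-en-1-one | CCOC1=C([Si](C(C)C)(C(C)C)C(C)C)C(=O)C1(Cl)Cl
F3 | step 2 | 3-ethoxy-2-(triisopropylsilyl)cyclobut-2-en-1-one | CCOC1=C([Si](C(C)C)(C(C)C)C(C)C)C(=O)C1
F4 | step 2 | 3-ethoxy-2-(triisopropylsilyl)buta-1,3-dien-1-one | CCOC(=C)C(=C=O)[Si](C(C)C)(C(C)C)C(C)C
F5 | step 1 | 2,2-dimethylbut-3-enal | C=CC(C)(C)C=O
F6 | step 1 | 1,1-dibromo-3,3-dimethylpenta-1,4-diene | C=CC(C)(C)C=C(Br)Br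
F7 | step 1 | (3,3-dimethylpent-4-en-1-yn-1-yl)lithium | [Li]C#CC(C)(C)C=C
F8 | step 12 | 2,6-dihydroxy-3-(2-methylbut-3-en-2-yl)-4-(triisopropylsilyloxy)benzaldehyde | C=CC(C)(C)c1c(O)c(C=O)c(O)cc1O[Si](C(C)C)(C(C)C)C(C)C
F9 | step 12 | 2-hydroxy-6-(methoxymethoxy)-3-(2-methylbut-3-en-2-yl)-4-(triisopropylsilyloxy)benzaldehyde | C=CC(C)(C)c1c(O)c(C=O)c(OCOC)cc1O[Si](C(C)C)(C(C)C)C(C)C
F10 | step 12 | 1-[2-hydroxy-6-(methoxymethoxy)-3-(2-methylbut-3-en-2-yl)-4-(triisopropylsilyloxy)phenyl]-2-(methoxymethoxy)ethan-1-ol (racemic) | C=CC(C)(C)c1c(O)c(C(O)COCOC)c(OCOC)cc1O[Si](C(C)C)(C(C)C)C(C)C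
F11 | step 12 | 1-[2-hydroxy-6-(methoxymethoxy)-3-(2-methylbut-3-en-2-yl)-4-(triisopropylsilyloxy)phenyl]-2-(methoxymethoxy)ethan-1-one | C=CC(C)(C)c1c(O)c(C(=O)COCOC)c(OCOC)cc1O[Si](C(C)C)(C(C)C)C(C)C
F12 | step 12 | 1-[2-hydroxy-6-(methoxymethoxy)-3-(2-methylbut-3-en-2-yl)-4-(triisopropylsilyloxy)phenyl]-2-(methoxymethoxy)-3-[8-(methoxymethoxy)-2,2-dimethyl-2H-chromen-6-yl]propane-1,3-dione (racemic; enolisable) | C=CC(C)(C)c1c(O)c(C(=O)C(OCOC)C(=O)c2cc(OCOC)c3OC(C)(C)C=Cc3c2)c(OCOC)cc1O[Si](C(C)C)(C(C)C)C(C)C
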